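**Plan**
1. Retrosynthesis: the seven benzyl ethers and the C4 ketone of unit 1 (the catechol flavanone) are installed last; ring C of unit 2 (the 4-hydroxyphenyl flavanone) is cut at C2''–aryl (conjugate arylation of a chromone), and the chromone goes back to a MOM-masked phenol.
2. In unit 1, C2(O)–C3(aryl)–C4(O) is an aldol-type triad and the C2 oxygen is O1, bonded to C8a of ring A. Cutting O1–C8a therefore opens ring C to a bromoaryl 1,3-diol monosilyl ether, in which the epimerisable cis C2/C3 pair can be made in an open chain with C4 kept as an ether.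
3. The chain is cut at C4–C4a (arylmagnesium plus aldehyde) and at C2–C3 (boron aldol of an arylacetyl oxazolidinone with 3,4-bis(benzyloxy)benzaldehyde); the arylacetic acid comes from 3,5-bis(benzyloxy)phenol by Claisen rearrangement.
4. Forward: chain assembly (steps 1–14), ring C of unit 1 by palladium-catalysed aryl–oxygen coupling (step 15), ring C of unit 2 as a chromone followed by arylation (steps 16–20), then desilylation, C4 oxidation and hydrogenolysis (steps 21–23).
5. Stereochemistry: C2 and C3 of unit 1 (both R, cis) come from the Evans syn-aldol with (R)-4-benzyloxazolidin-2-one; C2'' of unit 2 (R) comes from a rhodium/chiral bisphosphine aryl transfer; the C4 carbinol is transient.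

Key step: step 15

Remarks on the chemistry:
- Atoms of unit 1 carry plain numbers and atoms of unit 2 carry double primes. "Flv" stands for the group (2R,3R,4R)-5,7-bis(benzyloxy)-2-[3,4-bis(benzyloxy)phenyl]-4-[(tert-butyldimethylsilyl)oxy]chroman-3-yl (2,3-cis, 3,4-cis).
- Assumption: the carbinol centre made in step 12 is drawn as the Felkin–Anh epimer. It becomes the C4 carbonyl in step 22, so its epimer, if formed, would pass through the same steps to the same compound 32.

Step 1
Reactants: 1 3,5-bis(benzyloxy)phenol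
Product: 2 1-(allyloxy)-3,5-bis(benzyloxy)benzene
Conditions: allyl bromide, K2CO3, acetone, reflux
Reagents that add atoms: allyl bromide, C=CCBr
Why: Williamson etherification, in which the phenoxide formed with K2CO3 is O-alkylated by the allylic bromide in an SN2 reaction that leaves the benzyl ethers untouched.

Step 2
Reactants: 2 1-(allyloxy)-3,5-bis(benzyloxy)benzene
Product: 3 2-allyl-3,5-bis(benzyloxy)phenol
Conditions: N,N-diethylaniline, 190 °C
Reagents that add atoms: none
Why: Aromatic Claisen rearrangement ([3,3]-sigmatropic shift, then re-aromatising tautomerisation) moves the allyl group to an ortho carbon, and because the two ortho positions are equivalent a single C-allyl phenol with the side chain between OH and OBn is expected.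

Step 3
Reactants: 3 2-allyl-3,5-bis(benzyloxy)phenol
Product: 4 2-allyl-1,5-bis(benzyloxy)-3-(methoxymethoxy)benzene
Conditions: MOMCl, iPr2NEt, CH2Cl2, 0 °C → rt
Reagents that add atoms: chloromethyl methyl ether, COCCl
Why: MOM ether formation by base-mediated O-alkylation marks the oxygen that becomes O1'' of unit 2 with a group that is stable to base and organometallics and can later be removed without touching benzyl ethers.

Step 4
Reactants: 4 2-allyl-1,5-bis(benzyloxy)-3-(methoxymethoxy)benzene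
Product: 5 2-[2,4-bis(benzyloxy)-6-(methoxymethoxy)phenyl]acetaldehyde
Conditions: OsO4 (2 mol%), NaIO4, 2,6-lutidine, dioxane/H2O, rt
Reagents that add atoms: osmium tetroxide (catalytic oxygen carrier), O=[Os](=O)(=O)=O; sodium periodate, [Na+].[O-]I(=O)(=O)=O
Why: Lemieux–Johnson oxidation, in which catalytic dihydroxylation of the terminal alkene and periodate cleavage of the diol give the arylacetaldehyde while 2,6-lutidine suppresses side reactions of the diol.

Step 5
Reactants: 5 2-[2,4-bis(benzyloxy)-6-(methoxymethoxy)phenyl]acetaldehyde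
Product: 6 2-[2,4-bis(benzyloxy)-6-(methoxymethoxy)phenyl]acetic acid
Conditions: NaClO2, NaH2PO4, 2-methyl-2-butene, t-BuOH/H2O, rt
Reagents that add atoms: sodium chlorite, [Na+].[O-]Cl=O
Why: Pinnick oxidation converts the aldehyde into the acid under buffered conditions that spare the MOM ether, the alkene scavenger removing hypochlorous acid before it can chlorinate the electron-rich ring.

Step 6
Reactants: 6 2-[2,4-bis(benzyloxy)-6-(methoxymethoxy)phenyl]acetic acid; 7 (R)-4-benzyloxazolidin-2-one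
Product: 9 (R)-4-benzyl-3-{2-[2,4-bis(benzyloxy)-6-(methoxymethoxy)phenyl]acetyl}oxazolidin-2-one, via mixed pivalic anhydride 8 (not isolated)
Conditions: PivCl, Et3N, THF, −20 °C; then 7, LiCl, −20 °C → rt
Reagents that add atoms: none
Why: N-acylation of the oxazolidinone through a mixed pivalic anhydride (LiCl/Et3N variant) is a standard route to Evans imides and avoids strong base next to the acidic benzylic CH2 group.

Step 7
Reactants: 9 (R)-4-benzyl-3-{2-[2,4-bis(benzyloxy)-6-(methoxymethoxy)phenyl]acetyl}oxazolidin-2-one; 10 3,4-bis(benzyloxy)benzaldehyde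
Product: 12 (R)-4-benzyl-3-{(2R,3R)-3-[3,4-bis(benzyloxy)phenyl]-2-[2,4-bis(benzyloxy)-6-(methoxymethoxy)phenyl]-3-hydroxypropanoyl}oxazolidin-2-one, via Z-dibutylboron enolate 11 (not isolated)
Conditions: Bu2BOTf, iPr2NEt, CH2Cl2, 0 °C; then 10, −78 → 0 °C; pH 7 buffer, MeOH, H2O2, 0 °C
Reagents that add atoms: none
Why: Evans syn-aldol reaction, in which soft enolisation gives the Z-dibutylboron enolate that adds to the aldehyde through a closed Zimmerman–Traxler chair on the face remote from the auxiliary benzyl group, so that the (R)-auxiliary sets the aryl-bearing carbon (future C3, R) and the carbinol carbon (future C2, R) in a syn relationship, as is precedented for arylacetyl imides with aromatic aldehydes.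

Step 8
Reactants: 12 the aldol adduct
Product: 13 (R)-4-benzyl-3-{(2R,3R)-3-[3,4-bis(benzyloxy)phenyl]-2-[2,4-bis(benzyloxy)-6-(methoxymethoxy)phenyl]-3-[(triethylsilyl)oxy]propanoyl}oxazolidin-2-one
Conditions: TESCl, imidazole, DMF, rt
Reagents that add atoms: chlorotriethylsilane, CC[Si](Cl)(CC)CC
Why: Silylation of the secondary alcohol (TES ether formation) blocks retro-aldol cleavage and provides a group that can later be removed in the presence of a TBS ether.

Step 9
Reactants: 13 the TES-protected imide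
Product: 14 (2S,3R)-3-[3,4-bis(benzyloxy)phenyl]-2-[2,4-bis(benzyloxy)-6-(methoxymethoxy)phenyl]-3-[(triethylsilyl)oxy]propan-1-ol
Conditions: LiBH4, MeOH (1 equiv), THF, 0 °C
Reagents that add atoms: none
Why: Reductive cleavage of the N-acyl oxazolidinone with LiBH4 gives the primary alcohol and returns the auxiliary, hydride attacking the exocyclic carbonyl without enolisation so that the α-aryl centre is retained (the descriptor changes only because the priorities change).

Step 10
Reactants: 14 the primary alcohol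
Product: 15 (2R,3R)-3-[3,4-bis(benzyloxy)phenyl]-2-[2,4-bis(benzyloxy)-6-(methoxymethoxy)phenyl]-3-[(triethylsilyl)oxy]propanal
Conditions: Dess–Martin periodinane, NaHCO3, CH2Cl2, 0 °C; crude product used at once
Reagents that add atoms: none
Why: Dess–Martin oxidation under bicarbonate-buffered, base-free conditions should give the α-aryl aldehyde without epimerisation or β-elimination of the silyloxy group.

Step 11
Reactants: 16 1-bromo-3,5-bis(benzyloxy)benzene
Product: 17 1,5-bis(benzyloxy)-3-bromo-2-iodobenzene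
Conditions: NIS, CF3CO2H (cat.), MeCN, 0 °C → rt
Reagents that add atoms: N-iodosuccinimide, O=C1CCC(=O)N1I
Why: Electrophilic aromatic iodination goes to the carbon that is para to one benzyloxy group and ortho to the other, next to bromine, because the carbon flanked by both ethers is more hindered.

Step 12
Reactants: 17 1,5-bis(benzyloxy)-3-bromo-2-iodobenzene; 15 the aldehyde
Product: 19 (1R,2S,3R)-3-[3,4-bis(benzyloxy)phenyl]-1-[2,4-bis(benzyloxy)-6-bromophenyl]-2-[2,4-bis(benzyloxy)-6-(methoxymethoxy)phenyl]-3-[(triethylsilyl)oxy]propan-1-ol, via arylmagnesium chloride 18 (not isolated)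
Conditions: 17, iPrMgCl·LiCl, THF, −40 °C; then 15, −40 → −20 °C; aq. NH4Cl
Reagents that add atoms: none
Why: Iodine–magnesium exchange is far faster at C–I than at C–Br and gives an ortho-bromoaryl Grignard reagent that is stable below about −20 °C and adds to the aldehyde (Grignard 1,2-addition), Felkin–Anh attack anti to the α-aryl group being expected to give the carbinol drawn, a centre that later becomes the C4 carbonyl.

Step 13
Reactants: 19 the diaryl carbinol
Product: 20 tert-butyl{(1R,2R,3R)-3-[3,4-bis(benzyloxy)phenyl]-1-[2,4-bis(benzyloxy)-6-bromophenyl]-2-[2,4-bis(benzyloxy)-6-(methoxymethoxy)phenyl]-3-[(triethylsilyl)oxy]propoxy}dimethylsilane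
Conditions: TBSOTf, 2,6-lutidine, CH2Cl2, −78 → 0 °C
Reagents that add atoms: tert-butyldimethylsilyl trifluoromethanesulfonate, CC(C)(C)[Si](C)(C)OS(=O)(=O)C(F)(F)F
Why: Silylation with a silyl triflate reaches the hindered benzylic alcohol and masks the future C4 oxygen as a robust TBS ether, so that in the ring closure it can neither bind palladium nor be oxidised.

Step 14
Reactants: 20 the bis-silyl ether
Product: 21 (1R,2R,3R)-1-[3,4-bis(benzyloxy)phenyl]-3-[2,4-bis(benzyloxy)-6-bromophenyl]-2-[2,4-bis(benzyloxy)-6-(methoxymethoxy)phenyl]-3-[(tert-butyldimethylsilyl)oxy]propan-1-ol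
Conditions: HF·pyridine, pyridine, THF, 0 °C
Reagents that add atoms: none
Why: Selective desilylation, in which pyridine-buffered HF cleaves the less hindered and more labile TES ether much faster than the crowded TBS ether and so frees only the future C2 hydroxyl.

Step 15
Reactants: 21 the bromoaryl diol monosilyl ether
Product: 22 (2R,3R,4R)-5,7-bis(benzyloxy)-2-[3,4-bis(benzyloxy)phenyl]-3-[2,4-bis(benzyloxy)-6-(methoxymethoxy)phenyl]-4-[(tert-butyldimethylsilyl)oxy]chromane (2,3-cis, 3,4-cis)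
Conditions: Pd(OAc)2 (5 mol%), rac-2-(di-tert-butylphosphino)-1,1'-binaphthyl (6 mol%), Cs2CO3, toluene, 80 °C
Reagents that add atoms: none
Why: The aryl bromide adds oxidatively to the zerovalent palladium–phosphine complex, Cs2CO3 deprotonates the C2 hydroxyl and the alkoxide replaces bromide to give a seven-membered aryl(alkoxo)palladium chelate, and C–O reductive elimination forms the O1–C8a bond. The closest known reaction type is the Buchwald–Hartwig-type intramolecular etherification of secondary alcohols with aryl bromides, which gives chromans with retention at the carbinol carbon. Ring C of unit 1 closes as a six-membered ring in an exo sense, the C–Br bond that breaks lying outside the new ring. No stereocentre is created: only the O–H bond of the alcohol is engaged, so the syn C2/C3 relationship from the aldol is carried over as the cis-2,3 pattern, and C3 cannot epimerise because C4 is an ether and not a ketone. The step needs reductive elimination to outrun β-hydride loss from the benzylic alkoxide; the bulky, electron-rich di-tert-butylphosphine and the favourable six-membered closure should secure this, and the silyl group keeps the C4 oxygen off palladium.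

Step 16
Reactants: 22 the cis-flavan silyl ether
Product: 24 3,5-bis(benzyloxy)-2-Flv-phenol, via aryl trimethylsilyl ether 23 (not isolated)
Conditions: TMSOTf, 2,2'-bipyridyl, CH2Cl2, 0 °C → rt; then H2O
Reagents that add atoms: none
Why: Cleavage of the aryl MOM ether by the silyl triflate–bipyridyl complex runs through a pyridinium acetal and the aryl silyl ether under non-protic, weakly Lewis acidic conditions known to spare TBS and benzyl ethers, which matters because the C4 silyl ether sits on a benzylic carbon activated by three alkoxy groups.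

Step 17
Reactants: 24 the phenol
Product: 25 4,6-bis(benzyloxy)-3-Flv-2-hydroxybenzaldehyde
Conditions: MgCl2, Et3N, (CH2O)n, MeCN, reflux; aq. NH4Cl work-up
Reagents that add atoms: paraformaldehyde (as formaldehyde), C=O
Why: Magnesium phenoxide-directed ortho-formylation (Casnati–Skattebøl reaction) delivers the formyl group only to the free ortho carbon, the future C4a'' of unit 2, under mildly basic conditions.

Step 18
Reactants: 25 the salicylaldehyde
Product: 26 1-[4,6-bis(benzyloxy)-3-Flv-2-hydroxyphenyl]prop-2-yn-1-ol (both carbinol epimers)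
Conditions: ethynylmagnesium bromide (3 equiv), THF, 0 °C → rt; aq. NH4Cl
Reagents that add atoms: ethynylmagnesium bromide, C#C[Mg]Br
Why: Grignard 1,2-addition of the acetylide to the aldehyde (one equivalent being consumed by the phenol) installs the two remaining ring carbons, and the new carbinol centre, formed as a mixture of epimers, is of no consequence because it is oxidised in the next step.

Step 19
Reactants: 26 the propargylic alcohol
Product: 28 5,7-bis(benzyloxy)-8-Flv-4H-chromen-4-one, via hydroxyaryl ynone 27 (not isolated)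
Conditions: MnO2, CH2Cl2, rt; filter; K2CO3 (cat.), acetone, rt
Reagents that add atoms: none
Why: MnO2 selectively oxidises the benzylic, propargylic alcohol to the ynone, and the ortho phenoxide then closes ring C of unit 2 by 6-endo-dig oxa-Michael addition to give the chromone.

Step 20
Reactants: 28 the chromone; 29 4-(benzyloxy)phenylboronic acid
Product: 30 (2R)-5,7-bis(benzyloxy)-2-[4-(benzyloxy)phenyl]-8-Flv-chroman-4-one
Conditions: [Rh(OH)(cod)]2 (3 mol%), (R)-6,6'-dimethoxy-2,2'-bis[bis(3,4,5-trifluorophenyl)phosphino]-1,1'-biphenyl (7 mol%), CH2Cl2/H2O, 20 °C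
Reagents that add atoms: none
Why: Rhodium-catalysed asymmetric 1,4-addition of an arylboronic acid to a chromone (Hayashi–Miyaura reaction) with an electron-poor biaryl bisphosphine is established for 5,7-dioxygenated chromones, and the new C2'' centre is set by the ligand, the (R)-antipode being chosen by analogy with the stereochemical model for cyclic enones to deliver the aryl group to the Si face and give the 2R configuration.

Step 21
Reactants: 30 the flavanone–flavan silyl ether
Product: 31 (2R)-5,7-bis(benzyloxy)-2-[4-(benzyloxy)phenyl]-8-{(2R,3S,4R)-5,7-bis(benzyloxy)-2-[3,4-bis(benzyloxy)phenyl]-4-hydroxychroman-3-yl}chroman-4-one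
Conditions: TBAF, AcOH, THF, rt → 40 °C
Reagents that add atoms: none
Why: Fluoride-mediated desilylation buffered with acetic acid should remove the TBS group without opening the flavanone of unit 2 by retro-oxa-Michael reaction and without ionising the electron-rich benzylic C4 position (the C3 descriptor changes only because the priorities change).

Step 22
Reactants: 31 the C4 alcohol
Product: 32 (2R,3R)-5,7-bis(benzyloxy)-2-[3,4-bis(benzyloxy)phenyl]-3-{(2R)-5,7-bis(benzyloxy)-2-[4-(benzyloxy)phenyl]-4-oxochroman-8-yl}chroman-4-one (2,3-cis)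
Conditions: Dess–Martin periodinane, NaHCO3, CH2Cl2, 0 °C → rt
Reagents that add atoms: none
Why: Dess–Martin oxidation converts the C4 carbinol into the ketone under neutral conditions, removing the transient stereocentre while the now enolisable cis C3 centre is never exposed to soluble base.

Step 23
Reactants: 32 the hepta-O-benzyl biflavanone
Product: 33 (2R,3R)-2-(3,4-dihydroxyphenyl)-5,7-dihydroxy-3-[(2R)-5,7-dihydroxy-2-(4-hydroxyphenyl)-4-oxochroman-8-yl]chroman-4-one (2,3-cis), the target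
Conditions: H2 (1 atm), Pd/C, EtOAc/MeOH, rt
Reagents that add atoms: none
Why: Catalytic hydrogenolysis cleaves all seven benzyl ethers under neutral conditions at room temperature, where the aryl ketones and the benzylic ring C–O bonds of flavanones are normally preserved and the cis C2/C3 arrangement is not equilibrated.

**Compound list**
1 | 3,5-bis(benzyloxy)phenol | Oc1cc(OCc2ccccc2)cc(OCc2ccccc2)c1 | starting material
2 | 1-(allyloxy)-3,5-bis(benzyloxy)benzene | C=CCOc1cc(OCc2ccccc2)cc(OCc2ccccc2)c1 | intermediate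
3 | 2-allyl-3,5-bis(benzyloxy)phenol | C=CCc1c(O)cc(OCc2ccccc2)cc1OCc1ccccc1 | intermediate
4 | 2-allyl-1,5-bis(benzyloxy)-3-(methoxymethoxy)benzene | C=CCc1c(OCOC)cc(OCc2ccccc2)cc1OCc1ccccc1 | intermediate
5 | 2-[2,4-bis(benzyloxy)-6-(methoxymethoxy)phenyl]acetaldehyde | O=CCc1c(OCOC)cc(OCc2ccccc2)cc1OCc1ccccc1 | intermediate
6 | 2-[2,4-bis(benzyloxy)-6-(methoxymethoxy)phenyl]acetic acid | OC(=O)Cc1c(OCOC)cc(OCc2ccccc2)cc1OCc1ccccc1 | intermediate
7 | (R)-4-benzyloxazolidin-2-one | O=C1N[C@H](Cc2ccccc2)CO1 | starting material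
8 | 2-[2,4-bis(benzyloxy)-6-(methoxymethoxy)phenyl]acetic pivalic anhydride | CC(C)(C)C(=O)OC(=O)Cc1c(OCOC)cc(OCc2ccccc2)cc1OCc1ccccc1 | intermediate (not isolated)
9 | (R)-4-benzyl-3-{2-[2,4-bis(benzyloxy)-6-(methoxymethoxy)phenyl]acetyl}oxazolidin-2-one | O=C1OC[C@@H](Cc2ccccc2)N1C(=O)Cc1c(OCOC)cc(OCc2ccccc2)cc1OCc1ccccc1 | intermediate
10 | 3,4-bis(benzyloxy)benzaldehyde | O=Cc1ccc(OCc2ccccc2)c(OCc2ccccc2)c1 | starting material
11 | Z-dibutylboron enolate of 9 | CCCCB(CCCC)O/C(=C\c1c(OCOC)cc(OCc2ccccc2)cc1OCc1ccccc1)N1C(=O)OC[C@H]1Cc1ccccc1 | intermediate (not isolated)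
12 | (R)-4-benzyl-3-{(2R,3R)-3-[3,4-bis(benzyloxy)phenyl]-2-[2,4-bis(benzyloxy)-6-(methoxymethoxy)phenyl]-3-hydroxypropanoyl}oxazolidin-2-one | COCOc1cc(OCc2ccccc2)cc(OCc2ccccc2)c1[C@H]([C@@H](O)c1ccc(OCc2ccccc2)c(OCc2ccccc2)c1)C(=O)N1C(=O)OC[C@H]1Cc1ccccc1 | intermediate
13 | triethylsilyl ether of 12 | COCOc1cc(OCc2ccccc2)cc(OCc2ccccc2)c1[C@H]([C@@H](O[Si](CC)(CC)CC)c1ccc(OCc2ccccc2)c(OCc2ccccc2)c1)C(=O)N1C(=O)OC[C@H]1Cc1ccccc1 | intermediate
14 | (2S,3R)-3-[3,4-bis(benzyloxy)phenyl]-2-[2,4-bis(benzyloxy)-6-(methoxymethoxy)phenyl]-3-[(triethylsilyl)oxy]propan-1-ol | COCOc1cc(OCc2ccccc2)cc(OCc2ccccc2)c1[C@H]([C@@H](O[Si](CC)(CC)CC)c1ccc(OCc2ccccc2)c(OCc2ccccc2)c1)CO | intermediate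
15 | (2R,3R)-3-[3,4-bis(benzyloxy)phenyl]-2-[2,4-bis(benzyloxy)-6-(methoxymethoxy)phenyl]-3-[(triethylsilyl)oxy]propanal | COCOc1cc(OCc2ccccc2)cc(OCc2ccccc2)c1[C@H]([C@@H](O[Si](CC)(CC)CC)c1ccc(OCc2ccccc2)c(OCc2ccccc2)c1)C=O | intermediate
16 | 1-bromo-3,5-bis(benzyloxy)benzene | Brc1cc(OCc2ccccc2)cc(OCc2ccccc2)c1 | starting material
17 | 1,5-bis(benzyloxy)-3-bromo-2-iodobenzene | Brc1cc(OCc2ccccc2)cc(OCc2ccccc2)c1I | intermediate
18 | [2,4-bis(benzyloxy)-6-bromophenyl]magnesium chloride | Cl[Mg]c1c(Br)cc(OCc2ccccc2)cc1OCc1ccccc1 | intermediate (not isolated)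
19 | (1R,2S,3R)-3-[3,4-bis(benzyloxy)phenyl]-1-[2,4-bis(benzyloxy)-6-bromophenyl]-2-[2,4-bis(benzyloxy)-6-(methoxymethoxy)phenyl]-3-[(triethylsilyl)oxy]propan-1-ol | COCOc1cc(OCc2ccccc2)cc(OCc2ccccc2)c1[C@H]([C@@H](O[Si](CC)(CC)CC)c1ccc(OCc2ccccc2)c(OCc2ccccc2)c1)[C@@H](O)c1c(OCc2ccccc2)cc(OCc2ccccc2)cc1Br | intermediate
20 | tert-butyldimethylsilyl ether of 19 (1R,2R,3R) | COCOc1cc(OCc2ccccc2)cc(OCc2ccccc2)c1[C@H]([C@@H](O[Si](CC)(CC)CC)c1ccc(OCc2ccccc2)c(OCc2ccccc2)c1)[C@@H](O[Si](C)(C)C(C)(C)C)c1c(OCc2ccccc2)cc(OCc2ccccc2)cc1Br | intermediate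
21 | (1R,2R,3R)-1-[3,4-bis(benzyloxy)phenyl]-3-[2,4-bis(benzyloxy)-6-bromophenyl]-2-[2,4-bis(benzyloxy)-6-(methoxymethoxy)phenyl]-3-[(tert-butyldimethylsilyl)oxy]propan-1-ol | COCOc1cc(OCc2ccccc2)cc(OCc2ccccc2)c1[C@H]([C@@H](O)c1ccc(OCc2ccccc2)c(OCc2ccccc2)c1)[C@@H](O[Si](C)(C)C(C)(C)C)c1c(OCc2ccccc2)cc(OCc2ccccc2)cc1Br | intermediate (key-step precursor)
22 | (2R,3R,4R)-5,7-bis(benzyloxy)-2-[3,4-bis(benzyloxy)phenyl]-3-[2,4-bis(benzyloxy)-6-(methoxymethoxy)phenyl]-4-[(tert-butyldimethylsilyl)oxy]chromane | COCOc1cc(OCc2ccccc2)cc(OCc2ccccc2)c1[C@H]1[C@@H](O[Si](C)(C)C(C)(C)C)c2c(OCc3ccccc3)cc(OCc3ccccc3)cc2O[C@H]1c1ccc(OCc2ccccc2)c(OCc2ccccc2)c1 | intermediate (key-step product)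
23 | [3,5-bis(benzyloxy)-2-Flv-phenoxy]trimethylsilane | C[Si](C)(C)Oc1cc(OCc2ccccc2)cc(OCc2ccccc2)c1[C@H]1[C@@H](O[Si](C)(C)C(C)(C)C)c2c(OCc3ccccc3)cc(OCc3ccccc3)cc2O[C@H]1c1ccc(OCc2ccccc2)c(OCc2ccccc2)c1 | intermediate (not isolated)
24 | 3,5-bis(benzyloxy)-2-Flv-phenol | Oc1cc(OCc2ccccc2)cc(OCc2ccccc2)c1[C@H]1[C@@H](O[Si](C)(C)C(C)(C)C)c2c(OCc3ccccc3)cc(OCc3ccccc3)cc2O[C@H]1c1ccc(OCc2ccccc2)c(OCc2ccccc2)c1 | intermediate
25 | 4,6-bis(benzyloxy)-3-Flv-2-hydroxybenzaldehyde | Oc1c(C=O)c(OCc2ccccc2)cc(OCc2ccccc2)c1[C@H]1[C@@H](O[Si](C)(C)C(C)(C)C)c2c(OCc3ccccc3)cc(OCc3ccccc3)cc2O[C@H]1c1ccc(OCc2ccccc2)c(OCc2ccccc2)c1 | intermediate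
26 | 1-[4,6-bis(benzyloxy)-3-Flv-2-hydroxyphenyl]prop-2-yn-1-ol (carbinol centre as both epimers) | Oc1c(C(O)C#C)c(OCc2ccccc2)cc(OCc2ccccc2)c1[C@H]1[C@@H](O[Si](C)(C)C(C)(C)C)c2c(OCc3ccccc3)cc(OCc3ccccc3)cc2O[C@H]1c1ccc(OCc2ccccc2)c(OCc2ccccc2)c1 | intermediate
27 | 1-[4,6-bis(benzyloxy)-3-Flv-2-hydroxyphenyl]prop-2-yn-1-one | Oc1c(C(=O)C#C)c(OCc2ccccc2)cc(OCc2ccccc2)c1[C@H]1[C@@H](O[Si](C)(C)C(C)(C)C)c2c(OCc3ccccc3)cc(OCc3ccccc3)cc2O[C@H]1c1ccc(OCc2ccccc2)c(OCc2ccccc2)c1 | intermediate (not isolated)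
28 | 5,7-bis(benzyloxy)-8-Flv-4H-chromen-4-one | O=c1ccoc2c([C@H]3[C@@H](O[Si](C)(C)C(C)(C)C)c4c(OCc5ccccc5)cc(OCc5ccccc5)cc4O[C@H]3c3ccc(OCc4ccccc4)c(OCc4ccccc4)c3)c(OCc3ccccc3)cc(OCc3ccccc3)c12 | intermediate
29 | 4-(benzyloxy)phenylboronic acid | OB(O)c1ccc(OCc2ccccc2)cc1 | starting material
30 | (2R)-5,7-bis(benzyloxy)-2-[4-(benzyloxy)phenyl]-8-Flv-chroman-4-one | O=C1C[C@H](c2ccc(OCc3ccccc3)cc2)Oc2c1c(OCc1ccccc1)cc(OCc1ccccc1)c2[C@H]1[C@@H](O[Si](C)(C)C(C)(C)C)c2c(OCc3ccccc3)cc(OCc3ccccc3)cc2O[C@H]1c1ccc(OCc2ccccc2)c(OCc2ccccc2)c1 | intermediate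
31 | (2R)-5,7-bis(benzyloxy)-2-[4-(benzyloxy)phenyl]-8-{(2R,3S,4R)-5,7-bis(benzyloxy)-2-[3,4-bis(benzyloxy)phenyl]-4-hydroxychroman-3-yl}chroman-4-one | O=C1C[C@H](c2ccc(OCc3ccccc3)cc2)Oc2c1c(OCc1ccccc1)cc(OCc1ccccc1)c2[C@H]1[C@@H](O)c2c(OCc3ccccc3)cc(OCc3ccccc3)cc2O[C@H]1c1ccc(OCc2ccccc2)c(OCc2ccccc2)c1 | intermediate
32 | (2R,3R)-5,7-bis(benzyloxy)-2-[3,4-bis(benzyloxy)phenyl]-3-{(2R)-5,7-bis(benzyloxy)-2-[4-(benzyloxy)phenyl]-4-oxochroman-8-yl}chroman-4-one | O=C1C[C@H](c2ccc(OCc3ccccc3)cc2)Oc2c1c(OCc1ccccc1)cc(OCc1ccccc1)c2[C@H]1C(=O)c2c(OCc3ccccc3)cc(OCc3ccccc3)cc2O[C@H]1c1ccc(OCc2ccccc2)c(OCc2ccccc2)c1 | intermediate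
33 | (2R,3R)-2-(3,4-dihydroxyphenyl)-5,7-dihydroxy-3-[(2R)-5,7-dihydroxy-2-(4-hydroxyphenyl)-4-oxochroman-8-yl]chroman-4-one | O=C1C[C@H](c2ccc(O)cc2)Oc2c1c(O)cc(O)c2[C@H]1C(=O)c2c(O)cc(O)cc2O[C@H]1c1ccc(O)c(O)c1 | target

Total step count: 23. Longest linear sequence: 22 steps (from 1 through steps 1–10 and 12–23); step 11 is a one-step side branch.

**Steps most likely to fail**

Step 15. β-Hydride loss from the palladium alkoxide would oxidise the C2 carbinol and reduce the C–Br bond, or reductive elimination could stall in the crowded chelate. Fallback: starting from 21, Miyaura borylation (B2pin2, Pd(dppf)Cl2, KOAc, dioxane, 90 °C) would replace bromine by boron to give the arylboronic acid pinacol ester of 21 F1. Copper-mediated oxidative etherification (Chan–Lam coupling; Cu(OAc)2, DMAP, 4 Å sieves, O2, CH2Cl2, rt) would then join the C2 oxygen to C8a with retention and return to the route at 22. This forms the same bond from an aryl–boron rather than an aryl–halogen partner, through a copper alkoxide that is less prone to β-hydride loss.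

Step 12. The ortho-bromoarylmagnesium could lose magnesium halide to an aryne before it adds, or its basicity could enolise the hindered α-aryl aldehyde and scramble the future C3 centre. Fallback: starting from 15 and 17, a Nozaki–Hiyama–Kishi coupling (CrCl2, NiCl2 (cat.), DMF/THF, rt) would generate a non-basic arylchromium species selectively at the C–I bond in the presence of the aldehyde and give 19 directly. No preformed Grignard reagent is involved and the sequence passes through no new isolable compound (F0).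

Step 20. Aryl transfer to the electron-rich, 8-substituted chromone could be slow relative to protodeboronation, or face selectivity could be eroded by the neighbouring chiral flavan. Fallback: starting from 25, MeMgBr (THF, 0 °C) would give 1-[4,6-bis(benzyloxy)-3-Flv-2-hydroxyphenyl]ethan-1-ol F2, and MnO2 would oxidise it to the ortho-hydroxyacetophenone 1-[4,6-bis(benzyloxy)-3-Flv-2-hydroxyphenyl]ethan-1-one F3. Claisen–Schmidt condensation with commercial 4-(benzyloxy)benzaldehyde (KOH, EtOH, rt; the silyl ether tolerates base because C4 is not yet a ketone) would give the 2'-hydroxychalcone F4. 6-Endo oxa-Michael cyclisation (NaOAc, EtOH, reflux) would then close ring C of unit 2 through the O1''–C2'' bond and return to the route at 30. The C2'' epimer of 30 F5 formed alongside is a diastereomer, to be separated by chromatography and recycled to F4 with base.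

**Further compounds**
F1 | step 15 | (1R,2R,3R)-1-[3,4-bis(benzyloxy)phenyl]-3-[2,4-bis(benzyloxy)-6-(4,4,5,5-tetramethyl-1,3,2-dioxaborolan-2-yl)phenyl]-2-[2,4-bis(benzyloxy)-6-(methoxymethoxy)phenyl]-3-[(tert-butyldimethylsilyl)oxy]propan-1-ol | COCOc1cc(OCc2ccccc2)cc(OCc2ccccc2)c1[C@H]([C@@H](O)c1ccc(OCc2ccccc2)c(OCc2ccccc2)c1)[C@@H](O[Si](C)(C)C(C)(C)C)c1c(OCc2ccccc2)cc(OCc2ccccc2)cc1B1OC(C)(C)C(C)(C)O1
F0 | step 12 | none | none
F2 | step 20 | 1-[4,6-bis(benzyloxy)-3-Flv-2-hydroxyphenyl]ethan-1-ol (both carbinol epimers) | Oc1c(C(C)O)c(OCc2ccccc2)cc(OCc2ccccc2)c1[C@H]1[C@@H](O[Si](C)(C)C(C)(C)C)c2c(OCc3ccccc3)cc(OCc3ccccc3)cc2O[C@H]1c1ccc(OCc2ccccc2)c(OCc2ccccc2)c1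
F3 | step 20 | 1-[4,6-bis(benzyloxy)-3-Flv-2-hydroxyphenyl]ethan-1-one | Oc1c(C(C)=O)c(OCc2ccccc2)cc(OCc2ccccc2)c1[C@H]1[C@@H](O[Si](C)(C)C(C)(C)C)c2c(OCc3ccccc3)cc(OCc3ccccc3)cc2O[C@H]1c1ccc(OCc2ccccc2)c(OCc2ccccc2)c1
F4 | step 20 | (E)-1-[4,6-bis(benzyloxy)-3-Flv-2-hydroxyphenyl]-3-[4-(benzyloxy)phenyl]prop-2-en-1-one | Oc1c(C(=O)/C=C/c2ccc(OCc3ccccc3)cc2)c(OCc2ccccc2)cc(OCc2ccccc2)c1[C@H]1[C@@H](O[Si](C)(C)C(C)(C)C)c2c(OCc3ccccc3)cc(OCc3ccccc3)cc2O[C@H]1c1ccc(OCc2ccccc2)c(OCc2ccccc2)c1
F5 | step 20 | (2S)-5,7-bis(benzyloxy)-2-[4-(benzyloxy)phenyl]-8-Flv-chroman-4-one | O=C1C[C@@H](c2ccc(OCc3ccccc3)cc2)Oc2c1c(OCc1ccccc1)cc(OCc1ccccc1)c2[C@H]1[C@@H](O[Si](C)(C)C(C)(C)C)c2c(OCc3ccccc3)cc(OCc3ccccc3)cc2O[C@H]1c1ccc(OCc2ccccc2)c(OCc2ccccc2)c1
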